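The cyclopentanone is closed between C8 and C12 (prostanoid numbering: C8 carries the heptenoic acid chain, C9 the hydroxyl, C11 is the ring ketone, C12 carries the 3-oxooctyl chain). The feature exploited is the cis pair C9–O/C8–C7 next to the C11 ketone. C9–O and C6 are tied as a butenolide whose β-carbon is C8, and C11/C12 hang from C9 as a β-keto ester arm. One base-catalysed operation adds C12 to C8, giving the cis-fused cyclopentanone–lactone with C8 set by C9, and then joins C12 to oct-1-en-3-one, which delivers the whole lower chain. Decarboxylation, ketal protection, lactone reduction and Wittig olefination complete the acid.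

Key step: step 4

Remark on the chemistry: C12 is α to the C11 ketone and is treated as a centre under thermodynamic control; the enantiomer preference of the lipase in step 2 is assigned from its empirical size rule and is to be confirmed by chiral HPLC.

Step 1
Reactants: 1 tert-butyl 3-oxobutanoate; 2 prop-2-enal (acrolein)
Product: 3 tert-butyl (5RS)-5-hydroxy-3-oxohept-6-enoate (racemic)
Conditions: NaH (1.1 equiv), THF, 0 °C; n-BuLi (1.05 equiv), 0 °C; 2, −78 °C; aq NH4Cl
Reagents that add atoms: none
Why: The acetoacetate dianion reacts at its terminal carbon and should add 1,2 to the aldehyde at low temperature (dianion aldol addition); the carbinol centre forms as a racemate and is resolved in step 2.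

Step 2
Reactants: 3 tert-butyl (5RS)-5-hydroxy-3-oxohept-6-enoate; 4 ethenyl prop-2-enoate (vinyl acrylate)
Product: 5 tert-butyl (5S)-3-oxo-5-(prop-2-enoyloxy)hept-6-enoate
Conditions: Novozym 435 (immobilised Candida antarctica lipase B), 4 (3 equiv), BHT (cat.), t-BuOMe, 30 °C, stopped near half conversion; chromatography removes the unreacted (5R)-alcohol
Reagents that add atoms: none
Why: Lipase-catalysed kinetic resolution by irreversible acyl transfer from an enol ester; the vinyl group fits the small pocket and the keto ester arm the large one, so the (5S)-alcohol should be acylated, while the tert-butyl ester is too hindered to take part; no new stereocentre forms, the needed enantiomer is selected.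

Step 3
Reactants: 5 tert-butyl (5S)-3-oxo-5-(prop-2-enoyloxy)hept-6-enoate
Product: 6 tert-butyl 3-oxo-4-[(2S)-5-oxo-2,5-dihydrofuran-2-yl]butanoate
Conditions: second-generation Grubbs catalyst RuCl2(=CHPh)(H2IMes)(PCy3) (5 mol%), toluene (0.01 M), 80 °C, argon purge
Reagents that add atoms: none
Why: Ring-closing metathesis of the acrylate with the vinyl group should close the five-membered unsaturated lactone with loss of ethene; the stereocentre is not touched.

Step 4
Reactants: 6 tert-butyl 3-oxo-4-[(2S)-5-oxo-2,5-dihydrofuran-2-yl]butanoate; 7 oct-1-en-3-one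
Product: 9 tert-butyl (3aR,4S,6aS)-2,5-dioxo-4-(3-oxooctyl)hexahydro-2H-cyclopenta[b]furan-4-carboxylate, via bicyclic keto ester 8 (not isolated)
Conditions: Cs2CO3 (0.2 equiv), MeCN (0.05 M), 0 °C to rt; then 7 (1.2 equiv), rt; AcOH quench
Reagents that add atoms: none
Why: Cs2CO3 should deprotonate only the doubly activated carbon C12, whose enolate adds to the butenolide β-carbon C8 to form the C8–C12 bond; the lactone enolate is protonated by more keto ester, and the still acidic 8 then adds to enone 7 to give the quaternary C12 of 9. The closest known reaction type is the intramolecular Michael addition of a β-keto ester to an unsaturated ester, followed by the intermolecular Michael addition of a 2-alkoxycarbonylcyclopentanone to a vinyl ketone (double Michael cascade). The cyclopentanone closes in the 5-exo-trig mode with the enolate double bond exocyclic through the ester carbonyl (5-(enolexo)-exo-trig, geometrically allowed). C8 is controlled by C9: the three-atom tether reaches the butenolide only on the face from which it leaves C9 and a trans-fused bicyclo[3.3.0] skeleton is too strained, so C8–C7 ends cis to C9–O; C12 forms with the enone entering on the convex face, but this is provisional because the ester is removed in step 5. The step needs C-attack at C8 before E1cB opening of the lactone through C10 or racemisation at C9, which the catalytic weak base and the large acidity gap should secure, and single alkylation by 7, which cyclising first secures because only one acidic hydrogen then remains.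

Step 5
Reactants: 9 tert-butyl (3aR,4S,6aS)-2,5-dioxo-4-(3-oxooctyl)hexahydro-2H-cyclopenta[b]furan-4-carboxylate
Product: 12 (3a'R,4'R,6a'S)-4'-[2-(2-pentyl-1,3-dioxolan-2-yl)ethyl]hexahydrospiro[1,3-dioxolane-2,5'-cyclopenta[b]furan]-2'(3'H)-one, via keto acid 10 (not isolated), via diketo lactone 11 (not isolated)
Conditions: CF3CO2H/CH2Cl2 (1:4), 0 °C to rt; evaporate, toluene, 70 °C; then HOCH2CH2OH (8 equiv), TsOH·H2O (0.05 equiv), reflux, Dean–Stark trap
Reagents that add atoms: ethylene glycol OCCO
Why: Acid cleaves the tert-butyl ester with loss of 2-methylpropene, the β-keto acid loses CO2 on warming, and both ketones are then converted into dioxolanes, the glycol being added before the acid catalyst so that the 1,5-diketone is never heated with acid alone (no aldol closure); C12 should equilibrate through the enol and the enol ether to the epimer with the chain on the convex face, trans to C7 (thermodynamic control).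

Step 6
Reactants: 12 (3a'R,4'R,6a'S)-4'-[2-(2-pentyl-1,3-dioxolan-2-yl)ethyl]hexahydrospiro[1,3-dioxolane-2,5'-cyclopenta[b]furan]-2'(3'H)-one
Product: 13 (3a'R,4'R,6a'S)-4'-[2-(2-pentyl-1,3-dioxolan-2-yl)ethyl]hexahydro-2'H-spiro[1,3-dioxolane-2,5'-cyclopenta[b]furan]-2'-ol (lactol, mixture of anomers)
Conditions: i-Bu2AlH (1.1 equiv), toluene, −78 °C; MeOH, aq potassium sodium tartrate
Reagents that add atoms: none
Why: Partial reduction of a γ-lactone to the lactol through the tetrahedral aluminium alkoxide that persists at low temperature; the ketals are inert and no skeletal stereocentre changes.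

Step 7
Reactants: 13 the lactol; 14 (4-carboxybutyl)triphenylphosphonium bromide
Product: 15 (5Z)-7-{(6R,7R,8S)-8-hydroxy-6-[2-(2-pentyl-1,3-dioxolan-2-yl)ethyl]-1,4-dioxaspiro[4.4]nonan-7-yl}hept-5-enoic acid
Conditions: 14 (3.5 equiv), KOt-Bu (7 equiv), THF, 0 °C, 30 min; then 13, 0 °C to rt; cold aq citric acid to pH 5
Reagents that add atoms: none
Why: Wittig olefination of the open hydroxy aldehyde form of the lactol with the non-stabilised carboxylate ylide should give the Z alkene through the kinetically favoured cis-oxaphosphetane and frees the C9 hydroxyl; the ketals shield both ketones from ylide and base.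

Step 8
Reactants: 15 (5Z)-7-{(6R,7R,8S)-8-hydroxy-6-[2-(2-pentyl-1,3-dioxolan-2-yl)ethyl]-1,4-dioxaspiro[4.4]nonan-7-yl}hept-5-enoic acid
Product: 16 (5Z)-7-[(1R,2R,5S)-5-hydroxy-3-oxo-2-(3-oxooctyl)cyclopentyl]hept-5-enoic acid (13,14-dihydro-15-keto-PGD2)
Conditions: AcOH/H2O/THF (6:3:1), 40 °C, monitored; silica chromatography
Reagents that add atoms: water O
Why: Acid-catalysed hydrolysis of both dioxolanes (the cyclopentanone ketal is among the more labile, since the change from sp3 to sp2 relieves ring strain) at an acidity under which the β-hydroxy ketone should persist; C12, again α to the ketone, keeps its more stable trans arrangement.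

Compound list
1 | tert-butyl 3-oxobutanoate | CC(=O)CC(=O)OC(C)(C)C | starting material
2 | prop-2-enal (acrolein) | C=CC=O | starting material
3 | tert-butyl (5RS)-5-hydroxy-3-oxohept-6-enoate | C=CC(O)CC(=O)CC(=O)OC(C)(C)C | intermediate
4 | ethenyl prop-2-enoate (vinyl acrylate) | C=CC(=O)OC=C | starting material
5 | tert-butyl (5S)-3-oxo-5-(prop-2-enoyloxy)hept-6-enoate | C=C[C@@H](OC(=O)C=C)CC(=O)CC(=O)OC(C)(C)C | intermediate
6 | tert-butyl 3-oxo-4-[(2S)-5-oxo-2,5-dihydrofuran-2-yl]butanoate | O=C1C=C[C@H](CC(=O)CC(=O)OC(C)(C)C)O1 | intermediate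
7 | oct-1-en-3-one | CCCCCC(=O)C=C | starting material
8 | tert-butyl (3aR,6aS)-2,5-dioxohexahydro-2H-cyclopenta[b]furan-4-carboxylate (C4 epimers and enol) | O=C(OC(C)(C)C)C1C(=O)C[C@@H]2OC(=O)C[C@H]12 | intermediate
9 | tert-butyl (3aR,4S,6aS)-2,5-dioxo-4-(3-oxooctyl)hexahydro-2H-cyclopenta[b]furan-4-carboxylate | CCCCCC(=O)CC[C@@]1(C(=O)OC(C)(C)C)C(=O)C[C@@H]2OC(=O)C[C@H]12 | intermediate
10 | (3aR,4S,6aS)-2,5-dioxo-4-(3-oxooctyl)hexahydro-2H-cyclopenta[b]furan-4-carboxylic acid | CCCCCC(=O)CC[C@@]1(C(=O)O)C(=O)C[C@@H]2OC(=O)C[C@H]12 | intermediate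
11 | (3aR,4R,6aS)-4-(3-oxooctyl)hexahydro-2H-cyclopenta[b]furan-2,5-dione | CCCCCC(=O)CC[C@H]1C(=O)C[C@@H]2OC(=O)C[C@H]12 | intermediate
12 | (3a'R,4'R,6a'S)-4'-[2-(2-pentyl-1,3-dioxolan-2-yl)ethyl]hexahydrospiro[1,3-dioxolane-2,5'-cyclopenta[b]furan]-2'(3'H)-one | CCCCCC1(OCCO1)CC[C@H]2C3(OCCO3)C[C@@H]4OC(=O)C[C@H]24 | intermediate
13 | (3a'R,4'R,6a'S)-4'-[2-(2-pentyl-1,3-dioxolan-2-yl)ethyl]hexahydro-2'H-spiro[1,3-dioxolane-2,5'-cyclopenta[b]furan]-2'-ol (anomers) | CCCCCC1(OCCO1)CC[C@H]2C3(OCCO3)C[C@@H]4OC(O)C[C@H]24 | intermediate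
14 | (4-carboxybutyl)triphenylphosphonium bromide | OC(=O)CCCC[P+](c1ccccc1)(c1ccccc1)c1ccccc1.[Br-] | starting material
15 | (5Z)-7-{(6R,7R,8S)-8-hydroxy-6-[2-(2-pentyl-1,3-dioxolan-2-yl)ethyl]-1,4-dioxaspiro[4.4]nonan-7-yl}hept-5-enoic acid | CCCCCC1(OCCO1)CC[C@H]2C3(OCCO3)C[C@H](O)[C@@H]2C/C=C\CCCC(=O)O | intermediate
16 | (5Z)-7-[(1R,2R,5S)-5-hydroxy-3-oxo-2-(3-oxooctyl)cyclopentyl]hept-5-enoic acid | CCCCCC(=O)CC[C@H]1C(=O)C[C@H](O)[C@@H]1C/C=C\CCCC(=O)O | target

Total step count: 8. Longest linear sequence: 8 steps (from 1 or 2 to 16).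

Steps most likely to fail

Step 4. Deprotonation at C10 or at C9 instead of C12 could open the lactone by E1cB elimination or erode the configuration at C9 before the C–C bond forms, or the Michael equilibrium could lie on the open side. The fallback sets out from 6 and comes back at 8, forming the same C8–C12 bond by carbene chemistry. Hydrogenation of 6 (H2, Pd on carbon, EtOAc) should give tert-butyl 3-oxo-4-[(2R)-5-oxooxolan-2-yl]butanoate F1. Diazo transfer (4-acetamidobenzenesulfonyl azide, Et3N, MeCN) should give tert-butyl 2-diazo-3-oxo-4-[(2R)-5-oxooxolan-2-yl]butanoate F2. Rh2(OAc)4 (1 mol%) in CH2Cl2 at 40 °C should then effect intramolecular 1,5 C–H insertion into the ring methylene next to the stereocentre. Ring strain again allows only the cis-fused 8, which is alkylated with 7 under Et3N catalysis to 9.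

Step 8. Acid could promote loss of water from the β-hydroxy ketone towards the conjugated cyclopentenone, or aldol closure of the freed 1,5-diketone, while the ring ketal is still hydrolysing. The fallback sets out from 9 and comes back at 16, using ketals that cleave under far weaker acid. The same acid cleavage and decarboxylation, followed by HC(OMe)3, MeOH and pyridinium tosylate at rt, should give (3aR,4R,6aS)-4-(3,3-dimethoxyoctyl)-5,5-dimethoxyhexahydro-2H-cyclopenta[b]furan-2-one F3. Reduction with i-Bu2AlH should give the lactol (3aR,4R,6aS)-4-(3,3-dimethoxyoctyl)-5,5-dimethoxyhexahydro-2H-cyclopenta[b]furan-2-ol F4. Wittig reaction with 14 should give (5Z)-7-[(1R,2R,5S)-2-(3,3-dimethoxyoctyl)-5-hydroxy-3,3-dimethoxycyclopentyl]hept-5-enoic acid F5. Aqueous oxalic acid (1%) in THF at 0 °C should then release 16.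

Step 2. The lipase could discriminate the enantiomers poorly or transfer the acryloyl group too slowly. The fallback sets out from 1 and comes back at 5, replacing resolution by catalytic asymmetric C–C bond formation. Double silylation of 1 (Et3N, Me3SiCl; then LiN(i-Pr)2, Me3SiCl) should give 1-tert-butoxy-1,3-bis(trimethylsilyloxy)buta-1,3-diene F6. Vinylogous Mukaiyama aldol addition to 2, catalysed by Ti(Oi-Pr)4 and (S)-BINOL (sense of induction assigned by analogy, to be checked), with acidic desilylation, should give tert-butyl (5S)-5-hydroxy-3-oxohept-6-enoate F7. Acryloyl chloride and i-Pr2NEt in CH2Cl2 at −20 °C should then give 5.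

Further compounds
F1 | step 4 | tert-butyl 3-oxo-4-[(2R)-5-oxooxolan-2-yl]butanoate | O=C1CC[C@H](CC(=O)CC(=O)OC(C)(C)C)O1
F2 | step 4 | tert-butyl 2-diazo-3-oxo-4-[(2R)-5-oxooxolan-2-yl]butanoate | O=C1CC[C@H](CC(=O)C(=[N+]=[N-])C(=O)OC(C)(C)C)O1
F3 | step 8 | (3aR,4R,6aS)-4-(3,3-dimethoxyoctyl)-5,5-dimethoxyhexahydro-2H-cyclopenta[b]furan-2-one | CCCCCC(OC)(OC)CC[C@H]1C(OC)(OC)C[C@@H]2OC(=O)C[C@H]12
F4 | step 8 | (3aR,4R,6aS)-4-(3,3-dimethoxyoctyl)-5,5-dimethoxyhexahydro-2H-cyclopenta[b]furan-2-ol | CCCCCC(OC)(OC)CC[C@H]1C(OC)(OC)C[C@@H]2OC(O)C[C@H]12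
F5 | step 8 | (5Z)-7-[(1R,2R,5S)-2-(3,3-dimethoxyoctyl)-5-hydroxy-3,3-dimethoxycyclopentyl]hept-5-enoic acid | CCCCCC(OC)(OC)CC[C@H]1C(OC)(OC)C[C@H](O)[C@@H]1C/C=C\CCCC(=O)O
F6 | step 2 | 1-tert-butoxy-1,3-bis(trimethylsilyloxy)buta-1,3-diene | C=C(O[Si](C)(C)C)C=C(OC(C)(C)C)O[Si](C)(C)C
F7 | step 2 | tert-butyl (5S)-5-hydroxy-3-oxohept-6-enoate | C=C[C@@H](O)CC(=O)CC(=O)OC(C)(C)C
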